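**Plan**

- Retrosynthesis: the three benzyl ethers come off last. The C3 stereocentre is traced through the cis-isoflavan-4-ol back to a flat isoflavone (C2=C3).
- Ring C of the isoflavone is cut at O1–C8a and C3–C4. This gives an arylacetaldehyde (ring B with C3, C2 and O1) and a 2-fluoro-4-alkoxybenzoyl chloride (ring A with C4).
- Enabling feature: the C4 carbonyl sits on C4a, ortho to C8a, and the C7 oxygen is meta to C8a. A 2-fluoroaroyl unit is therefore a 1,3-bis-electrophile (acyl C4, and C8a by SNAr). The aldehyde enolate is the matching C3/O1 bis-nucleophile, C3 being benzylic to ring B.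
- Ring B comes from 2,3,4-trihydroxybenzaldehyde. The 1,1-dimethylallyl group arrives at C5 by aromatic Claisen rearrangement of the 4-O-prenyl ether, followed by O-methylation and Wittig homologation (C3–C2 bond).
- Forward order: ring B is finished first, ring A is bought, and ring C closes in the key step.
- Stereochemistry: C3 is set (S) by Ru-catalysed asymmetric transfer hydrogenation with dynamic kinetic resolution to the cis-(3S,4S) alcohol, followed by reoxidation at C4.

Key step: step 8

Remark: C3 is the only stereocentre and the configuration asked for is (3S); 4-(benzyloxy)-2-fluorobenzoic acid is taken as a purchasable starting material.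

Abbreviation used in the steps: Ar = 2,3-bis(benzyloxy)-4-methoxy-5-(2-methylbut-3-en-2-yl)phenyl.

**Route**

Step 1
Reactants: 1 2,3,4-trihydroxybenzaldehyde
Product: 2 2,3-dihydroxy-4-[(3-methylbut-2-en-1-yl)oxy]benzaldehyde
Conditions: prenyl bromide (1.05 equiv), KHCO3, DMF, rt
Reagents that add atoms: prenyl bromide, CC(C)=CCBr
Why: Williamson etherification with a weak base should alkylate only O4, the most acidic phenol (para to the formyl group), because O2 is held in a hydrogen bond to the aldehyde and O3 is flanked on both sides.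

Step 2
Reactants: 2 2,3-dihydroxy-4-[(3-methylbut-2-en-1-yl)oxy]benzaldehyde
Product: 3 2,3-bis(benzyloxy)-4-[(3-methylbut-2-en-1-yl)oxy]benzaldehyde
Conditions: BnBr (2.5 equiv), K2CO3, DMF, 60 °C
Reagents that add atoms: benzyl bromide, BrCc1ccccc1
Why: Williamson benzylation of the two remaining phenols, with benzyl chosen because it outlasts the thermal, basic, reductive and oxidative steps and can be removed at the end without hydrogen gas.

Step 3
Reactants: 3 2,3-bis(benzyloxy)-4-[(3-methylbut-2-en-1-yl)oxy]benzaldehyde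
Product: 5 2,3-bis(benzyloxy)-4-hydroxy-5-(2-methylbut-3-en-2-yl)benzaldehyde, via dienone 4 (not isolated)
Conditions: PhNEt2, 190 °C, sealed tube, Ar
Reagents that add atoms: none
Why: Aromatic Claisen rearrangement, in which the [3,3] shift transposes the prenyl group onto C5, the only free ortho carbon (C3 carries a benzyloxy group and the para carbon C1 is substituted), giving the 1,1-dimethylallyl group before dienone 4 tautomerises to the phenol; the basic solvent should suppress acid-catalysed cyclisation of the product.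

Step 4
Reactants: 5 2,3-bis(benzyloxy)-4-hydroxy-5-(2-methylbut-3-en-2-yl)benzaldehyde
Product: 6 2,3-bis(benzyloxy)-4-methoxy-5-(2-methylbut-3-en-2-yl)benzaldehyde
Conditions: MeI, K2CO3, DMF, rt
Reagents that add atoms: methyl iodide, CI
Why: Williamson methylation of a phenoxide that is acidified by the para formyl group and, although flanked, is open to the small electrophile.

Step 5
Reactants: 6 2,3-bis(benzyloxy)-4-methoxy-5-(2-methylbut-3-en-2-yl)benzaldehyde
Product: 7 2,3-bis(benzyloxy)-4-methoxy-1-(2-methoxyethenyl)-5-(2-methylbut-3-en-2-yl)benzene (E/Z mixture)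
Conditions: MeOCH2PPh3Cl, KOt-Bu, THF, 0 °C → rt
Reagents that add atoms: (methoxymethyl)triphenylphosphonium chloride, COC[P+](c1ccccc1)(c1ccccc1)c1ccccc1.[Cl-]
Why: Wittig reaction with the methoxymethylene ylide gives the one-carbon-homologated enol ether, whose E/Z geometry does not matter because it is lost on hydrolysis.

Step 6
Reactants: 7 2,3-bis(benzyloxy)-4-methoxy-1-(2-methoxyethenyl)-5-(2-methylbut-3-en-2-yl)benzene
Product: 8 2-Ar-acetaldehyde, that is 2-[2,3-bis(benzyloxy)-4-methoxy-5-(2-methylbut-3-en-2-yl)phenyl]acetaldehyde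
Conditions: aq. HCl (2 M), THF, 45 °C
Reagents that add atoms: water, O
Why: Acid-catalysed enol ether hydrolysis through the hemiacetal should give the arylacetaldehyde, while benzyl ethers, the aryl methyl ether and the monosubstituted alkene are inert to dilute aqueous acid.

Step 7
Reactants: 9 4-(benzyloxy)-2-fluorobenzoic acid
Product: 10 4-(benzyloxy)-2-fluorobenzoyl chloride
Conditions: (COCl)2, DMF (cat.), CH2Cl2, 0 °C → rt
Reagents that add atoms: oxalyl chloride, O=C(Cl)C(=O)Cl
Why: Standard DMF-catalysed (Vilsmeier-type) conversion of a carboxylic acid into its chloride, which leaves the aryl fluoride and the benzyl ether untouched.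

Step 8
Reactants: 8 2-Ar-acetaldehyde (1.15 equiv); 10 4-(benzyloxy)-2-fluorobenzoyl chloride
Product: 13 7-(benzyloxy)-3-Ar-4H-chromen-4-one (the isoflavone), via enol ester 11 (not isolated), via formyl ketone 12 (not isolated)
Conditions: Et3N (1.2 equiv), DMAP (0.2 equiv), MeCN, 0 °C → rt; then Cs2CO3 (3 equiv), 80 °C
Reagents that add atoms: none
Why: Proposed new method: Et3N/DMAP first O-acylates the enolate of 8 with 10 to enol ester 11; DMAP (helped by free enolate from the slight excess of 8) then reopens 11 to an acylpyridinium–enolate pair that recombines at the benzylic carbon C3, and Cs2CO3 removes the C-acyl isomer 12 as its stabilised enolate, whose oxygen O1 displaces fluoride from C8a by addition–elimination. The closest known reaction types are the Steglich-type and cyanide-catalysed O-to-C acyl shifts of enol esters to 1,3-dicarbonyl compounds (not shown for an aldehyde enol ester, hence the label) and the base-mediated closure of 2-fluoroaryl 1,3-dicarbonyl compounds to chromones. Ring C closes 6-endo-trig: O1 adds to the trigonal C8a of the vinylogous acyl unit C8a=C4a–C4=O, the Meisenheimer charge is taken up by the C4 carbonyl, and loss of fluoride restores ring A. No stereocentre arises, because C3 is trigonal in 13 and the E/Z geometry of 11 is lost in the ion pair. The step needs C- over O-acylation and ring closure ahead of aldehyde self-condensation: O-acylation is reversible under nucleophilic catalysis whereas C-acylation is made irreversible by deprotonation and then by fluoride loss, the acid chloride is present before the base so the enolate is capped as it forms, and C8a is the only carbon bearing a leaving group, ortho to the C4 carbonyl and meta (not para) to the C7 benzyloxy donor.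

Step 9
Reactants: 13 7-(benzyloxy)-3-Ar-4H-chromen-4-one
Product: 15 (3S,4S)-7-(benzyloxy)-3-Ar-3,4-dihydro-2H-chromen-4-ol (cis), via racemic isoflavanone 14 (not isolated)
Conditions: RuCl[(S,S)-TsDPEN](p-cymene) (3 mol%), HCO2H/Et3N (5:2), EtOAc, 45 °C
Reagents that add atoms: none
Why: Asymmetric transfer hydrogenation, a known cascade for isoflavones: the Ru hydride should first reduce C2=C3 in the conjugate sense to isoflavanone 14, which racemises quickly at C3 through its enol in the amine buffer, and the (S,S) catalyst then delivers hydride to C4 in its usual sense for aryl ketones (4S) and anti to the C3 aryl group, so dynamic kinetic resolution funnels the material to the cis-(3S,4S) alcohol, while the isolated terminal alkene is not a substrate for this outer-sphere hydride.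

Step 10
Reactants: 15 (3S,4S)-7-(benzyloxy)-3-Ar-3,4-dihydro-2H-chromen-4-ol
Product: 16 (3S)-7-(benzyloxy)-3-Ar-2,3-dihydro-4H-chromen-4-one
Conditions: Dess–Martin periodinane, CH2Cl2, 0 °C → rt
Reagents that add atoms: none
Why: Dess–Martin oxidation returns C4 to the ketone under non-basic conditions, so the C3 stereocentre, now alpha to the carbonyl, should not be enolised.

Step 11
Reactants: 16 (3S)-7-(benzyloxy)-3-Ar-2,3-dihydro-4H-chromen-4-one
Product: 17 (3S)-3-[2,3-dihydroxy-4-methoxy-5-(2-methylbut-3-en-2-yl)phenyl]-7-hydroxy-2,3-dihydro-4H-chromen-4-one (target)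
Conditions: BCl3, C6HMe5, CH2Cl2, −78 °C; then H2O
Reagents that add atoms: none
Why: Lewis-acid debenzylation with a non-basic cation scavenger: BCl3 should cleave the three aryl benzyl ethers at −78 °C while pentamethylbenzene traps the benzyl cations by Friedel–Crafts alkylation, and at this temperature without base the C3–H is not removed, the aryl methyl ether is kept, and the alkene that hydrogenolysis would saturate is untouched.

**Compound list**

1 | 2,3,4-trihydroxybenzaldehyde | O=Cc1ccc(O)c(O)c1O | starting material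
2 | 2,3-dihydroxy-4-[(3-methylbut-2-en-1-yl)oxy]benzaldehyde | O=Cc1ccc(OCC=C(C)C)c(O)c1O | intermediate
3 | 2,3-bis(benzyloxy)-4-[(3-methylbut-2-en-1-yl)oxy]benzaldehyde | O=Cc1ccc(OCC=C(C)C)c(OCc2ccccc2)c1OCc1ccccc1 | intermediate
4 | 5,6-bis(benzyloxy)-3-(2-methylbut-3-en-2-yl)-4-oxocyclohexa-1,5-diene-1-carbaldehyde (Claisen dienone, not isolated) | O=CC1=CC(C(C)(C)C=C)C(=O)C(OCc2ccccc2)=C1OCc1ccccc1 | intermediate
5 | 2,3-bis(benzyloxy)-4-hydroxy-5-(2-methylbut-3-en-2-yl)benzaldehyde | O=Cc1cc(C(C)(C)C=C)c(O)c(OCc2ccccc2)c1OCc1ccccc1 | intermediate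
6 | 2,3-bis(benzyloxy)-4-methoxy-5-(2-methylbut-3-en-2-yl)benzaldehyde | O=Cc1cc(C(C)(C)C=C)c(OC)c(OCc2ccccc2)c1OCc1ccccc1 | intermediate
7 | 2,3-bis(benzyloxy)-4-methoxy-1-(2-methoxyethenyl)-5-(2-methylbut-3-en-2-yl)benzene (E/Z mixture) | COC=Cc1cc(C(C)(C)C=C)c(OC)c(OCc2ccccc2)c1OCc1ccccc1 | intermediate
8 | 2-[2,3-bis(benzyloxy)-4-methoxy-5-(2-methylbut-3-en-2-yl)phenyl]acetaldehyde | O=CCc1cc(C(C)(C)C=C)c(OC)c(OCc2ccccc2)c1OCc1ccccc1 | intermediate
9 | 4-(benzyloxy)-2-fluorobenzoic acid | OC(=O)c1ccc(OCc2ccccc2)cc1F | starting material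
10 | 4-(benzyloxy)-2-fluorobenzoyl chloride | O=C(Cl)c1ccc(OCc2ccccc2)cc1F | intermediate
11 | 2-[2,3-bis(benzyloxy)-4-methoxy-5-(2-methylbut-3-en-2-yl)phenyl]ethenyl 4-(benzyloxy)-2-fluorobenzoate (E/Z, not isolated) | O=C(OC=Cc1cc(C(C)(C)C=C)c(OC)c(OCc2ccccc2)c1OCc1ccccc1)c1ccc(OCc2ccccc2)cc1F | intermediate
12 | 2-[2,3-bis(benzyloxy)-4-methoxy-5-(2-methylbut-3-en-2-yl)phenyl]-3-[4-(benzyloxy)-2-fluorophenyl]-3-oxopropanal (mainly as its enol, not isolated) | O=CC(C(=O)c1ccc(OCc2ccccc2)cc1F)c1cc(C(C)(C)C=C)c(OC)c(OCc2ccccc2)c1OCc1ccccc1 | intermediate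
13 | 7-(benzyloxy)-3-[2,3-bis(benzyloxy)-4-methoxy-5-(2-methylbut-3-en-2-yl)phenyl]-4H-chromen-4-one | O=c1c(-c2cc(C(C)(C)C=C)c(OC)c(OCc3ccccc3)c2OCc2ccccc2)coc2cc(OCc3ccccc3)ccc12 | intermediate
14 | racemic 7-(benzyloxy)-3-[2,3-bis(benzyloxy)-4-methoxy-5-(2-methylbut-3-en-2-yl)phenyl]-2,3-dihydro-4H-chromen-4-one (not isolated) | O=C1c2ccc(OCc3ccccc3)cc2OCC1c1cc(C(C)(C)C=C)c(OC)c(OCc2ccccc2)c1OCc1ccccc1 | intermediate
15 | (3S,4S)-7-(benzyloxy)-3-[2,3-bis(benzyloxy)-4-methoxy-5-(2-methylbut-3-en-2-yl)phenyl]-3,4-dihydro-2H-chromen-4-ol (cis) | C=CC(C)(C)c1cc([C@H]2COc3cc(OCc4ccccc4)ccc3[C@H]2O)c(OCc2ccccc2)c(OCc2ccccc2)c1OC | intermediate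
16 | (3S)-7-(benzyloxy)-3-[2,3-bis(benzyloxy)-4-methoxy-5-(2-methylbut-3-en-2-yl)phenyl]-2,3-dihydro-4H-chromen-4-one | C=CC(C)(C)c1cc([C@H]2COc3cc(OCc4ccccc4)ccc3C2=O)c(OCc2ccccc2)c(OCc2ccccc2)c1OC | intermediate
17 | (3S)-3-[2,3-dihydroxy-4-methoxy-5-(2-methylbut-3-en-2-yl)phenyl]-7-hydroxy-2,3-dihydro-4H-chromen-4-one | C=CC(C)(C)c1cc([C@H]2COc3cc(O)ccc3C2=O)c(O)c(O)c1OC | target

**Count**

Total steps: 11. Longest linear sequence: 10 steps (steps 1–6 and 8–11, from compound 1).

**Steps most likely to fail, with fallbacks**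

Step 8. The O-to-C acyl transfer may stall at the enol ester, or the aldehyde enolate may condense with itself before it is acylated. The fallback uses known chemistry, Stork enamine acylation. It sets out from 8: condensation with morpholine (4 Å molecular sieves, toluene, rt) should give the enamine 4-[(E)-2-Ar-ethenyl]morpholine F1. C-acylation of F1 with 10 (Et3N, toluene, 60 °C) should give the enaminone 2-Ar-1-[4-(benzyloxy)-2-fluorophenyl]-3-(morpholin-4-yl)prop-2-en-1-one F2. Hydrolysis with aqueous HCl in THF releases formyl ketone 12, and K2CO3 in DMF at 80 °C closes it by SNAr to 13, where the route is rejoined.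

Step 3. At the temperature needed, the prenyl group may be lost by fragmentation, or the 1,1-dimethylallyl phenol may migrate further or cyclise onto the neighbouring oxygen. The fallback replaces the sigmatropic shift by a cross-coupling and sets out from 1. Selective 4-O-methylation (MeI, Li2CO3, DMF) gives 2,3-dihydroxy-4-methoxybenzaldehyde F3. Benzylation (BnBr, K2CO3, DMF) gives 2,3-bis(benzyloxy)-4-methoxybenzaldehyde F4. Bromination with NBS in MeCN should go to C5 (ortho to the methoxy group, para to the C2 ether, meta to the formyl group) and give 2,3-bis(benzyloxy)-5-bromo-4-methoxybenzaldehyde F5. A branch-selective Suzuki–Miyaura coupling with 3-methylbut-2-enylboronic acid pinacol ester (Pd(OAc)2, a bulky biarylphosphine chosen for attack at the tertiary allyl terminus, K3PO4, THF/H2O) then gives 6, where the route is rejoined.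

Step 11. Configuration at C3 may erode by enolisation while the ketone is bound to the Lewis acid or during the acidic quench. The fallback moves the debenzylation to the achiral isoflavone and ends with silyl ethers that buffered fluoride removes; it sets out from 13. BCl3 and pentamethylbenzene (CH2Cl2, −78 °C) give 7-hydroxy-3-[2,3-dihydroxy-4-methoxy-5-(2-methylbut-3-en-2-yl)phenyl]-4H-chromen-4-one F6. TBSCl and imidazole in DMF give the tris(tert-butyldimethylsilyl) ether of that isoflavone F7. Transfer hydrogenation as in step 9 passes through the racemising tris-silyl isoflavanone F8 and should give the cis-(3S,4S) tris-silyl isoflavan-4-ol F9. Dess–Martin oxidation gives the (3S) tris-silyl isoflavanone F10. HF·pyridine in THF/pyridine at 0 °C then removes the silyl groups and gives 17, the end of the route.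

**Further compounds**

F1 | step 8 | 4-[(E)-2-[2,3-bis(benzyloxy)-4-methoxy-5-(2-methylbut-3-en-2-yl)phenyl]ethenyl]morpholine | C1COCCN1/C=C/c1cc(C(C)(C)C=C)c(OC)c(OCc2ccccc2)c1OCc1ccccc1
F2 | step 8 | 2-[2,3-bis(benzyloxy)-4-methoxy-5-(2-methylbut-3-en-2-yl)phenyl]-1-[4-(benzyloxy)-2-fluorophenyl]-3-(morpholin-4-yl)prop-2-en-1-one | O=C(C(=CN1CCOCC1)c1cc(C(C)(C)C=C)c(OC)c(OCc2ccccc2)c1OCc1ccccc1)c1ccc(OCc2ccccc2)cc1F
F3 | step 3 | 2,3-dihydroxy-4-methoxybenzaldehyde | COc1ccc(C=O)c(O)c1O
F4 | step 3 | 2,3-bis(benzyloxy)-4-methoxybenzaldehyde | COc1ccc(C=O)c(OCc2ccccc2)c1OCc1ccccc1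
F5 | step 3 | 2,3-bis(benzyloxy)-5-bromo-4-methoxybenzaldehyde | COc1c(Br)cc(C=O)c(OCc2ccccc2)c1OCc1ccccc1
F6 | step 11 | 7-hydroxy-3-[2,3-dihydroxy-4-methoxy-5-(2-methylbut-3-en-2-yl)phenyl]-4H-chromen-4-one | O=c1c(-c2cc(C(C)(C)C=C)c(OC)c(O)c2O)coc2cc(O)ccc12
F7 | step 11 | 7-[(tert-butyldimethylsilyl)oxy]-3-[2,3-bis[(tert-butyldimethylsilyl)oxy]-4-methoxy-5-(2-methylbut-3-en-2-yl)phenyl]-4H-chromen-4-one | O=c1c(-c2cc(C(C)(C)C=C)c(OC)c(O[Si](C)(C)C(C)(C)C)c2O[Si](C)(C)C(C)(C)C)coc2cc(O[Si](C)(C)C(C)(C)C)ccc12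
F8 | step 11 | racemic 7-[(tert-butyldimethylsilyl)oxy]-3-[2,3-bis[(tert-butyldimethylsilyl)oxy]-4-methoxy-5-(2-methylbut-3-en-2-yl)phenyl]-2,3-dihydro-4H-chromen-4-one (not isolated) | O=C1c2ccc(O[Si](C)(C)C(C)(C)C)cc2OCC1c1cc(C(C)(C)C=C)c(OC)c(O[Si](C)(C)C(C)(C)C)c1O[Si](C)(C)C(C)(C)C
F9 | step 11 | (3S,4S)-7-[(tert-butyldimethylsilyl)oxy]-3-[2,3-bis[(tert-butyldimethylsilyl)oxy]-4-methoxy-5-(2-methylbut-3-en-2-yl)phenyl]-3,4-dihydro-2H-chromen-4-ol | C=CC(C)(C)c1cc([C@H]2COc3cc(O[Si](C)(C)C(C)(C)C)ccc3[C@H]2O)c(O[Si](C)(C)C(C)(C)C)c(O[Si](C)(C)C(C)(C)C)c1OC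
F10 | step 11 | (3S)-7-[(tert-butyldimethylsilyl)oxy]-3-[2,3-bis[(tert-butyldimethylsilyl)oxy]-4-methoxy-5-(2-methylbut-3-en-2-yl)phenyl]-2,3-dihydro-4H-chromen-4-one | C=CC(C)(C)c1cc([C@H]2COc3cc(O[Si](C)(C)C(C)(C)C)ccc3C2=O)c(O[Si](C)(C)C(C)(C)C)c(O[Si](C)(C)C(C)(C)C)c1OC
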